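**Strategy.** The bicyclic core is cut at O2–C3 and C4a=C5. The conjugated O2–C3=C4–C4a=C5–C6=O unit that runs across rings A and B is treated as what remains when a chain oxidised at C3, C4a and C6 is cyclised and dehydrated. In one gold-catalysed operation the free C1 hydroxyl of an acyclic diynone closes ring A on the C3≡C4–C4a=O ynone, the C5≡C6 ethynyl carbinol is hydrated, and the new C5 methyl condenses with C4a to close ring B. The precursor already holds C7, C8, C8a and the three side-chain stereocentres. It is made by opening a malate-derived γ-lactone (fragment 2) with the acetylide of an enyne from L-allo-isoleucine (fragment 1).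

Key step: step 13

Numbering: core atoms keep their isochromene numbers (C1, O2, C3, C4, C4a, C5–C8, C8a) in all intermediates; side-chain atoms are primed.
Assumption: 23 and 24 are drawn as open γ-hydroxy ynones; each may sit partly as its five-membered hemiketal (O7 on C4a), a ring–chain tautomer that feeds the open form.

**Fragment 1 (steps 1–6)**

Step 1
Reactants: 1 L-allo-isoleucine
Product: 2 (2S,3R)-2-hydroxy-3-methylpentanoic acid
Conditions: NaNO2, 1 M H2SO4, H2O, 0 °C to rt
Reagents that add atoms: water, O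
Why: Diazotisation of an α-amino acid: the carboxylate expels N2 to give an α-lactone that water reopens, a double inversion, so C2 keeps its S configuration and C3 is not touched.

Step 2
Reactants: 2 (2S,3R)-2-hydroxy-3-methylpentanoic acid
Product: 3 (2S,3R)-2-hydroxy-N-methoxy-N,3-dimethylpentanamide
Conditions: MeNHOMe·HCl, EDC·HCl, HOBt, N-methylmorpholine, CH2Cl2, 0 °C to rt
Reagents that add atoms: N,O-dimethylhydroxylamine hydrochloride, Cl.CNOC
Why: Carbodiimide amide coupling through the HOBt active ester works on unprotected α-hydroxy acids, which cannot racemise by the azlactone path, and gives the Weinreb amide.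

Step 3
Reactants: 3 (2S,3R)-2-hydroxy-N-methoxy-N,3-dimethylpentanamide
Product: 4 (2S,3R)-2-[(tert-butyldimethylsilyl)oxy]-N-methoxy-N,3-dimethylpentanamide
Conditions: TBSOTf, 2,6-lutidine, CH2Cl2, 0 °C
Reagents that add atoms: tert-butyldimethylsilyl trifluoromethanesulfonate, CC(C)(C)[Si](C)(C)OS(=O)(=O)C(F)(F)F
Why: Silylation with a silyl triflate and a hindered pyridine base is reliable on a hindered secondary hydroxyl and installs a bulky, non-chelating group, which step 5 needs for Felkin–Anh control.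

Step 4
Reactants: 4 (2S,3R)-2-[(tert-butyldimethylsilyl)oxy]-N-methoxy-N,3-dimethylpentanamide
Product: 5 (3S,4R)-3-[(tert-butyldimethylsilyl)oxy]-4-methylhexan-2-one
Conditions: MeMgBr, THF, −78 to 0 °C; H2O
Reagents that add atoms: methylmagnesium bromide, C[Mg]Br
Why: Weinreb ketone synthesis: the chelated tetrahedral magnesium adduct survives until work-up, so only one methyl adds and the α-stereocentre is not enolised.

Step 5
Reactants: 5 (3S,4R)-3-[(tert-butyldimethylsilyl)oxy]-4-methylhexan-2-one; 6 1,4-bis(trimethylsilyl)buta-1,3-diyne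
Product: 8 (5R,6S,7R)-6-[(tert-butyldimethylsilyl)oxy]-5,7-dimethyl-1-(trimethylsilyl)nona-1,3-diyn-5-ol, via lithium (trimethylsilyl)butadiynide 7 (not isolated)
Conditions: 6, MeLi·LiBr, THF, rt; then 5, −78 °C; H2O at −78 °C
Reagents that add atoms: 1,4-bis(trimethylsilyl)buta-1,3-diyne (6), C[Si](C)(C)C#CC#C[Si](C)(C)C
Why: 1,2-Addition of a lithium acetylide under polar Felkin–Anh (non-chelation) control: with the silyloxy group anti to the incoming nucleophile and the acetylide passing the C3 hydrogen instead of the sec-butyl group, the new carbinol C5 (C3′ of the target) should form R.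

Step 6
Reactants: 8 (5R,6S,7R)-6-[(tert-butyldimethylsilyl)oxy]-5,7-dimethyl-1-(trimethylsilyl)nona-1,3-diyn-5-ol
Product: 10 (3E,5R,6S,7R)-6-[(tert-butyldimethylsilyl)oxy]-5,7-dimethylnon-3-en-1-yn-5-ol (fragment 1), via C-silylated enyne 9 (not isolated)
Conditions: NaAlH2(OCH2CH2OMe)2, THF, 0 °C to rt; then MeOH, K2CO3 (cat.), rt; aq KNaC4H4O6
Reagents that add atoms: none
Why: Alkoxide-directed trans-hydroalumination of a propargylic alcohol reduces only the triple bond next to the carbinol and gives the E alkene after protonolysis, and the methoxide formed on the methanol quench then cleaves the alkynyl–silicon bond (protodesilylation).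

**Fragment 2 (steps 7–10)**

Step 7
Reactants: 11 dimethyl (R)-malate; 12 formaldehyde
Product: 15 methyl (3S,4R)-4-hydroxy-5-oxooxolane-3-carboxylate, via malate dianion 13 (not isolated), via open diol diester 14 (not isolated)
Conditions: LiN(SiMe3)2 (2.1 equiv), THF, −78 to −20 °C; CH2O (g), −78 °C; AcOH; then TsOH (cat.), CH2Cl2, rt
Reagents that add atoms: formaldehyde (12), C=O
Why: Fráter–Seebach reaction, here as an aldol with monomeric formaldehyde: the lithium-bridged alkoxide–enolate is attacked anti to the C2 ester, which sets C8a (3S in 14, anti to the C8 hydroxyl), and acid then closes the new primary hydroxyl onto the adjacent ester (5-exo-trig lactonisation), which masks O1 and tells the two esters apart.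

Step 8
Reactants: 15 methyl (3S,4R)-4-hydroxy-5-oxooxolane-3-carboxylate
Product: 17 methyl (3S,4R)-4,5-dihydroxy-5-methyloxolane-3-carboxylate (lactol, both C5 anomers), via trimethylsilyl ether 16 (not isolated)
Conditions: TMSCl, Et3N, CH2Cl2, 0 °C; then MeLi (1.05 equiv), THF, −78 °C; AcOH, THF/H2O, 0 °C
Reagents that add atoms: methyllithium, [Li]C
Why: Mono-addition of an organolithium to a silylated γ-lactone, as used for 1-deoxy ketoses: the lactone carbonyl, s-cis and activated by the α-silyloxy group, should react at −78 °C before the branched methyl ester, the lithium hemiketalate resists a second addition, and mild acid removes the transient trimethylsilyl group.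

Step 9
Reactants: 17 methyl (3S,4R)-4,5-dihydroxy-5-methyloxolane-3-carboxylate; 18 ethynylmagnesium bromide
Product: 20 (3S,4R,5R)-5-ethynyl-4-hydroxy-3-(hydroxymethyl)-5-methyloxolan-2-one, via open triol ester 19 (not isolated)
Conditions: HC≡CMgBr (4 equiv), THF, −20 °C to rt; H2O; then TsOH (cat.), CH2Cl2, rt
Reagents that add atoms: ethynylmagnesium bromide (18), C#C[Mg]Br
Why: Grignard addition under the Cram chelate (cyclic) model: the lactol reacts through its keto tautomer, magnesium bridges the C8 alkoxide and the ketone oxygen in a five-membered chelate, the acetylide enters anti to the C8a branch and sets C7 (4R in 19), and the tertiary oxygen then closes onto the ester to the γ-lactone, which masks O7 and leaves C4a as the only acyl group.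

Step 10
Reactants: 20 (3S,4R,5R)-5-ethynyl-4-hydroxy-3-(hydroxymethyl)-5-methyloxolan-2-one
Product: 21 (3S,4R,5R)-4-[(tert-butyldimethylsilyl)oxy]-3-{[(tert-butyldimethylsilyl)oxy]methyl}-5-ethynyl-5-methyloxolan-2-one (fragment 2)
Conditions: TBSOTf (2.4 equiv), 2,6-lutidine, CH2Cl2, −40 to 0 °C
Reagents that add atoms: tert-butyldimethylsilyl trifluoromethanesulfonate, CC(C)(C)[Si](C)(C)OS(=O)(=O)C(F)(F)F
Why: Silyl triflate silylation of the primary O1 and the hindered secondary O8 hydroxyls; O8 must stay silylated through step 13 so that only O1 can add to the ynone.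

**Union and endgame (steps 11–14)**

Step 11
Reactants: 10 (3E,5R,6S,7R)-6-[(tert-butyldimethylsilyl)oxy]-5,7-dimethylnon-3-en-1-yn-5-ol; 21 (3S,4R,5R)-4-[(tert-butyldimethylsilyl)oxy]-3-{[(tert-butyldimethylsilyl)oxy]methyl}-5-ethynyl-5-methyloxolan-2-one
Product: 23 (3R,4R,5S,9E,11R,12S,13R)-4,12-bis[(tert-butyldimethylsilyl)oxy]-5-{[(tert-butyldimethylsilyl)oxy]methyl}-3,11-dihydroxy-3,11,13-trimethylpentadec-9-ene-1,7-diyn-6-one, via dilithiated enyne 22 (not isolated)
Conditions: 10 (1.3 equiv), n-BuLi (2.6 equiv), THF, −78 °C; then 21, −78 °C; AcOH, −78 °C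
Reagents that add atoms: none
Why: Addition of a lithium acetylide to a γ-lactone: the lithium hemiketalate is stable at −78 °C, so a single acetylide adds and the cold acidic quench releases the γ-hydroxy ynone without a Weinreb amide; the conjugated enyne C–H is the more acidic alkyne, so proton transfer to the ethynyl group of 21 should not drain the nucleophile.

Step 12
Reactants: 23 (3R,4R,5S,9E,11R,12S,13R)-4,12-bis[(tert-butyldimethylsilyl)oxy]-5-{[(tert-butyldimethylsilyl)oxy]methyl}-3,11-dihydroxy-3,11,13-trimethylpentadec-9-ene-1,7-diyn-6-one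
Product: 24 (3R,4R,5S,9E,11R,12S,13R)-4,12-bis[(tert-butyldimethylsilyl)oxy]-3,11-dihydroxy-5-(hydroxymethyl)-3,11,13-trimethylpentadec-9-ene-1,7-diyn-6-one (key-step precursor)
Conditions: HF·pyridine, pyridine, THF, 0 °C
Reagents that add atoms: none
Why: Fluoride-mediated desilylation under buffered conditions distinguishes silyl ethers by steric access, so the primary O1 ether should be cleaved well before the two hindered secondary ones; any 25 formed by early cyclisation lies on the path of step 13.

Step 13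
Reactants: 24 (3R,4R,5S,9E,11R,12S,13R)-4,12-bis[(tert-butyldimethylsilyl)oxy]-3,11-dihydroxy-5-(hydroxymethyl)-3,11,13-trimethylpentadec-9-ene-1,7-diyn-6-one
Product: 28 (7S,8R,8aS)-8-[(tert-butyldimethylsilyl)oxy]-3-[(1E,3R,4S,5R)-4-[(tert-butyldimethylsilyl)oxy]-3-hydroxy-3,5-dimethylhept-1-en-1-yl]-7-hydroxy-7-methyl-1,7,8,8a-tetrahydro-6H-isochromen-6-one, via dihydropyranone alkynol 25 (not isolated), via dihydropyranone methyl ketone 26 (not isolated), via aldol adduct 27 (not isolated)
Conditions: Ph3PAuNTf2 (5 mol %), H2O (5 equiv), 1,4-dioxane, rt then 60 °C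
Reagents that add atoms: water, O
Why: Proposed new method: cationic monovalent gold activates the C3≡C4 ynone, the free O1 hydroxyl adds at C3 (β to the C4a carbonyl) and protodeauration gives dihydropyranone 25; the catalyst then hydrates the terminal C5≡C6 alkyne in the Markovnikov sense (assisted by the C7 hydroxyl or the C4a carbonyl oxygen) to methyl ketone 26, whose enol attacks the acid-activated vinylogous ester carbonyl C4a to give 27, and loss of water towards C5 delivers the O2–C3=C4–C4a=C5–C6=O chromophore of 28. The closest known reaction types are the gold-catalysed 6-endo cyclisation of β-hydroxy ynones to 2,3-dihydro-4H-pyran-4-ones, the gold-catalysed hydration of propargylic alcohols to α-hydroxy methyl ketones, and the hydrative alkyne–ketone carbocyclisation to cyclohexenones; running all three in one flask on a vinylogous ester acceptor is what is new. Ring A closes 6-endo-dig (O2–C3) and ring B closes by a 6-(enolendo)-exo-trig aldol (C4a–C5) followed by dehydration. No stereocentre is created, since C7, C8 and C8a come from 21 and the C4a carbinol of 27 is lost again. The step needs 6-endo over 5-exo attack, which ynone polarisation towards C3 secures, attack by O1 alone, which the silyl group on O8 and the E alkene (side-chain hydroxyls out of reach) secure, and hydration at C6, which the terminal alkyne secures. It also needs dehydration towards C5 and no β-elimination of the C8 silyloxy group through C8a; conjugation makes the C5 path the favoured one and the near-neutral, base-free medium is meant to prevent the elimination.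

Step 14
Reactants: 28 (7S,8R,8aS)-8-[(tert-butyldimethylsilyl)oxy]-3-[(1E,3R,4S,5R)-4-[(tert-butyldimethylsilyl)oxy]-3-hydroxy-3,5-dimethylhept-1-en-1-yl]-7-hydroxy-7-methyl-1,7,8,8a-tetrahydro-6H-isochromen-6-one
Product: 29 (7S,8R,8aS)-3-[(1E,3R,4S,5R)-3,4-dihydroxy-3,5-dimethylhept-1-en-1-yl]-7,8-dihydroxy-7-methyl-1,7,8,8a-tetrahydro-6H-isochromen-6-one (target, CNP0291643.7)
Conditions: HF·pyridine, pyridine, THF, 0 °C to rt
Reagents that add atoms: none
Why: Fluoride-mediated desilylation with HF·pyridine is base-free and only mildly acidic, so both secondary silyl ethers should be cleaved without epimerisation at C8a, β-elimination of O8 or ionisation of the tertiary allylic alcohol.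

**Compound list**

1 | L-allo-isoleucine, (2S,3R)-2-amino-3-methylpentanoic acid | CC[C@@H](C)[C@H](N)C(=O)O | starting material
2 | (2S,3R)-2-hydroxy-3-methylpentanoic acid | CC[C@@H](C)[C@H](O)C(=O)O | intermediate
3 | (2S,3R)-2-hydroxy-N-methoxy-N,3-dimethylpentanamide | CC[C@@H](C)[C@H](O)C(=O)N(C)OC | intermediate
4 | (2S,3R)-2-[(tert-butyldimethylsilyl)oxy]-N-methoxy-N,3-dimethylpentanamide | CC[C@@H](C)[C@H](O[Si](C)(C)C(C)(C)C)C(=O)N(C)OC | intermediate
5 | (3S,4R)-3-[(tert-butyldimethylsilyl)oxy]-4-methylhexan-2-one | CC[C@@H](C)[C@H](O[Si](C)(C)C(C)(C)C)C(C)=O | intermediate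
6 | 1,4-bis(trimethylsilyl)buta-1,3-diyne | C[Si](C)(C)C#CC#C[Si](C)(C)C | starting material
7 | lithium (trimethylsilyl)buta-1,3-diynide | [Li]C#CC#C[Si](C)(C)C | intermediate
8 | (5R,6S,7R)-6-[(tert-butyldimethylsilyl)oxy]-5,7-dimethyl-1-(trimethylsilyl)nona-1,3-diyn-5-ol | CC[C@@H](C)[C@H](O[Si](C)(C)C(C)(C)C)[C@](C)(O)C#CC#C[Si](C)(C)C | intermediate
9 | (3E,5R,6S,7R)-6-[(tert-butyldimethylsilyl)oxy]-5,7-dimethyl-1-(trimethylsilyl)non-3-en-1-yn-5-ol | CC[C@@H](C)[C@H](O[Si](C)(C)C(C)(C)C)[C@](C)(O)/C=C/C#C[Si](C)(C)C | intermediate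
10 | (3E,5R,6S,7R)-6-[(tert-butyldimethylsilyl)oxy]-5,7-dimethylnon-3-en-1-yn-5-ol (fragment 1) | CC[C@@H](C)[C@H](O[Si](C)(C)C(C)(C)C)[C@](C)(O)/C=C/C#C | intermediate
11 | dimethyl (R)-malate, dimethyl (2R)-2-hydroxybutanedioate | COC(=O)C[C@@H](O)C(=O)OC | starting material
12 | formaldehyde | C=O | starting material
13 | dilithium alkoxide–enolate of dimethyl (R)-malate | COC(O[Li])=C[C@@H](O[Li])C(=O)OC | intermediate
14 | dimethyl (2R,3S)-2-hydroxy-3-(hydroxymethyl)butanedioate | COC(=O)[C@@H](CO)[C@@H](O)C(=O)OC | intermediate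
15 | methyl (3S,4R)-4-hydroxy-5-oxooxolane-3-carboxylate | COC(=O)[C@H]1COC(=O)[C@@H]1O | intermediate
16 | methyl (3S,4R)-5-oxo-4-[(trimethylsilyl)oxy]oxolane-3-carboxylate | COC(=O)[C@H]1COC(=O)[C@@H]1O[Si](C)(C)C | intermediate
17 | methyl (3S,4R)-4,5-dihydroxy-5-methyloxolane-3-carboxylate (both C5 anomers) | COC(=O)[C@H]1COC(C)(O)[C@@H]1O | intermediate
18 | ethynylmagnesium bromide | C#C[Mg]Br | starting material
19 | methyl (2S,3R,4R)-3,4-dihydroxy-2-(hydroxymethyl)-4-methylhex-5-ynoate | COC(=O)[C@@H](CO)[C@@H](O)[C@](C)(O)C#C | intermediate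
20 | (3S,4R,5R)-5-ethynyl-4-hydroxy-3-(hydroxymethyl)-5-methyloxolan-2-one | C#C[C@@]1(C)OC(=O)[C@@H](CO)[C@H]1O | intermediate
21 | (3S,4R,5R)-4-[(tert-butyldimethylsilyl)oxy]-3-{[(tert-butyldimethylsilyl)oxy]methyl}-5-ethynyl-5-methyloxolan-2-one (fragment 2) | C#C[C@@]1(C)OC(=O)[C@@H](CO[Si](C)(C)C(C)(C)C)[C@H]1O[Si](C)(C)C(C)(C)C | intermediate
22 | dilithium alkoxide–acetylide of 10 | CC[C@@H](C)[C@H](O[Si](C)(C)C(C)(C)C)[C@](C)(O[Li])/C=C/C#C[Li] | intermediate
23 | (3R,4R,5S,9E,11R,12S,13R)-4,12-bis[(tert-butyldimethylsilyl)oxy]-5-{[(tert-butyldimethylsilyl)oxy]methyl}-3,11-dihydroxy-3,11,13-trimethylpentadec-9-ene-1,7-diyn-6-one | CC[C@@H](C)[C@H](O[Si](C)(C)C(C)(C)C)[C@](C)(O)/C=C/C#CC(=O)[C@@H](CO[Si](C)(C)C(C)(C)C)[C@@H](O[Si](C)(C)C(C)(C)C)[C@](C)(O)C#C | intermediate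
24 | (3R,4R,5S,9E,11R,12S,13R)-4,12-bis[(tert-butyldimethylsilyl)oxy]-3,11-dihydroxy-5-(hydroxymethyl)-3,11,13-trimethylpentadec-9-ene-1,7-diyn-6-one (key-step precursor) | CC[C@@H](C)[C@H](O[Si](C)(C)C(C)(C)C)[C@](C)(O)/C=C/C#CC(=O)[C@@H](CO)[C@@H](O[Si](C)(C)C(C)(C)C)[C@](C)(O)C#C | intermediate
25 | (3S)-3-[(1R,2R)-1-[(tert-butyldimethylsilyl)oxy]-2-hydroxy-2-methylbut-3-yn-1-yl]-6-[(1E,3R,4S,5R)-4-[(tert-butyldimethylsilyl)oxy]-3-hydroxy-3,5-dimethylhept-1-en-1-yl]-2,3-dihydro-4H-pyran-4-one | CC[C@@H](C)[C@H](O[Si](C)(C)C(C)(C)C)[C@](C)(O)/C=C/C1=CC(=O)[C@@H](CO1)[C@@H](O[Si](C)(C)C(C)(C)C)[C@](C)(O)C#C | intermediate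
26 | (3S)-3-[(1R,2S)-1-[(tert-butyldimethylsilyl)oxy]-2-hydroxy-2-methyl-3-oxobutyl]-6-[(1E,3R,4S,5R)-4-[(tert-butyldimethylsilyl)oxy]-3-hydroxy-3,5-dimethylhept-1-en-1-yl]-2,3-dihydro-4H-pyran-4-one | CC[C@@H](C)[C@H](O[Si](C)(C)C(C)(C)C)[C@](C)(O)/C=C/C1=CC(=O)[C@@H](CO1)[C@@H](O[Si](C)(C)C(C)(C)C)[C@](C)(O)C(C)=O | intermediate
27 | (7S,8R,8aS)-8-[(tert-butyldimethylsilyl)oxy]-3-[(1E,3R,4S,5R)-4-[(tert-butyldimethylsilyl)oxy]-3-hydroxy-3,5-dimethylhept-1-en-1-yl]-4a,7-dihydroxy-7-methyl-1,4a,5,7,8,8a-hexahydro-6H-isochromen-6-one (C4a epimers) | CC[C@@H](C)[C@H](O[Si](C)(C)C(C)(C)C)[C@](C)(O)/C=C/C1=CC2(O)CC(=O)[C@@](C)(O)[C@H](O[Si](C)(C)C(C)(C)C)[C@@H]2CO1 | intermediate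
28 | (7S,8R,8aS)-8-[(tert-butyldimethylsilyl)oxy]-3-[(1E,3R,4S,5R)-4-[(tert-butyldimethylsilyl)oxy]-3-hydroxy-3,5-dimethylhept-1-en-1-yl]-7-hydroxy-7-methyl-1,7,8,8a-tetrahydro-6H-isochromen-6-one (key-step product) | CC[C@@H](C)[C@H](O[Si](C)(C)C(C)(C)C)[C@](C)(O)/C=C/C1=CC2=CC(=O)[C@@](C)(O)[C@H](O[Si](C)(C)C(C)(C)C)[C@@H]2CO1 | intermediate
29 | (7S,8R,8aS)-3-[(1E,3R,4S,5R)-3,4-dihydroxy-3,5-dimethylhept-1-en-1-yl]-7,8-dihydroxy-7-methyl-1,7,8,8a-tetrahydro-6H-isochromen-6-one (CNP0291643.7) | CC[C@@H](C)[C@H](O)[C@](C)(O)/C=C/C1=CC2=CC(=O)[C@@](C)(O)[C@H](O)[C@@H]2CO1 | target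

**Counts and risks**

Total step count: 14. Longest linear sequence: 10 steps (steps 1–6, then 11–14).

The three steps most likely to fail:

Step 13. The cascade may stall after ring A or after hydration, because the vinylogous ester carbonyl is a weak aldol acceptor. Meyer–Schuster rearrangement of the ethynyl carbinol, or loss of the C8 silyloxy group through C8a, may also compete. Fallback: the three events are run as separate, known reactions, setting out from 24 and coming back at 28. Anhydrous Ph3PAuNTf2 in CH2Cl2 over 4 Å molecular sieves (6-endo cyclisation of a β-hydroxy ynone) should allow 25 to be isolated. Catalytic Hg(OTf)2 with tetramethylurea in wet MeCN (Markovnikov hydration of a terminal alkyne) should convert 25 into 26. Pyrrolidinium acetate in toluene at 60 °C (enamine aldol condensation, the ring-closing half of a Robinson annulation) should take 26 through 27 to 28. This sequence makes no compound outside the list.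

Step 8. Methyllithium may attack the methyl ester, or add twice if the hemiketalate collapses, so the chemoselectivity for the lactone carbonyl may be lost. Fallback: a Weinreb route from 15 back to 17. Me2AlN(OMe)Me (from AlMe3 and MeNHOMe·HCl, CH2Cl2, 0 °C) should open only the lactone to methyl (2S,3R)-3-hydroxy-2-(hydroxymethyl)-4-[methoxy(methyl)amino]-4-oxobutanoate F1. TESCl and imidazole, applied at once to stop relactonisation, should give the bis(triethylsilyl) ether F2. MeMgBr at −78 °C should convert the amide, not the branched ester, into the methyl ketone F3. AcOH/THF/H2O should then remove both triethylsilyl groups and let the keto diol close to lactol 17.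

Step 5. Facial selectivity may be poor, because a methyl ketone gives the Felkin–Anh model little steric bias. Fallback: the order of the two carbon nucleophiles is reversed and chelation is used, setting out from 3 and coming back at 8. 4-Methoxybenzyl trichloroacetimidate with catalytic TfOH should give the 4-methoxybenzyl ether F4. Lithium diynide 7 should convert this Weinreb amide into the diynyl ketone F5. MeMgBr in Et2O at −78 °C should add under Cram chelate control (magnesium bridging the benzylic ether oxygen and the carbonyl oxygen, methyl entering opposite the sec-butyl group) to give the 5R carbinol F6. DDQ in wet CH2Cl2 should free the diol F7. TBSOTf (1 equiv) with 2,6-lutidine at −78 °C should silylate only the secondary hydroxyl and deliver 8.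

**Further compounds**

F0 | step 13 | none | none
F1 | step 8 | methyl (2S,3R)-3-hydroxy-2-(hydroxymethyl)-4-[methoxy(methyl)amino]-4-oxobutanoate | COC(=O)[C@@H](CO)[C@@H](O)C(=O)N(C)OC
F2 | step 8 | methyl (2S,3R)-4-[methoxy(methyl)amino]-4-oxo-3-[(triethylsilyl)oxy]-2-{[(triethylsilyl)oxy]methyl}butanoate | COC(=O)[C@@H](CO[Si](CC)(CC)CC)[C@@H](O[Si](CC)(CC)CC)C(=O)N(C)OC
F3 | step 8 | methyl (2S,3R)-4-oxo-3-[(triethylsilyl)oxy]-2-{[(triethylsilyl)oxy]methyl}pentanoate | COC(=O)[C@@H](CO[Si](CC)(CC)CC)[C@@H](O[Si](CC)(CC)CC)C(C)=O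
F4 | step 5 | (2S,3R)-N-methoxy-2-[(4-methoxybenzyl)oxy]-N,3-dimethylpentanamide | CC[C@@H](C)[C@H](OCc1ccc(OC)cc1)C(=O)N(C)OC
F5 | step 5 | (6S,7R)-6-[(4-methoxybenzyl)oxy]-7-methyl-1-(trimethylsilyl)nona-1,3-diyn-5-one | CC[C@@H](C)[C@H](OCc1ccc(OC)cc1)C(=O)C#CC#C[Si](C)(C)C
F6 | step 5 | (5R,6S,7R)-6-[(4-methoxybenzyl)oxy]-5,7-dimethyl-1-(trimethylsilyl)nona-1,3-diyn-5-ol | CC[C@@H](C)[C@H](OCc1ccc(OC)cc1)[C@](C)(O)C#CC#C[Si](C)(C)C
F7 | step 5 | (5R,6S,7R)-5,7-dimethyl-1-(trimethylsilyl)nona-1,3-diyne-5,6-diol | CC[C@@H](C)[C@H](O)[C@](C)(O)C#CC#C[Si](C)(C)C
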